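**Strategy.** Each oxolane ring of the target carries an unsubstituted O–CH2 (C5) next to the fully substituted carbinol C4. Both rings are therefore disconnected to C4=C5 enol ethers, and the two C4=C5 bonds are made in one operation by a double ring-closing metathesis that closes both 2,3-dihydrofurans with C2 and C3 already set. The precursor is a biaryl-linked tetraene: two (1S,2R)-1-aryl-2-(3-arylprop-1-en-2-yl)propane-1,3-diol units, each with an O-vinyl ether on the benzylic oxygen, a 1,1-disubstituted alkene and a pivalate on the primary oxygen. The tertiary hydroxyls are added afterwards to the enol ethers, anti to the C3 side chains.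

Key step: step 17

Remark: each oxolane ring is numbered O1, C2 (aryl), C3 (CH2O), C4 (benzyl), C5 (OCH2); ring B is the biaryl ring on C2 of the first oxolane, ring C the biaryl ring of the C4 benzyl group of the second; compounds 1, 3, 5, 8, 14 and 22 are taken as purchasable.

**Route**

Step 1
Reactants: 1 5-bromovanillin (3-bromo-4-hydroxy-5-methoxybenzaldehyde)
Product: 2 4-(benzyloxy)-3-bromo-5-methoxybenzaldehyde
Conditions: BnBr, K2CO3, DMF, 60 °C
Reagents that add atoms: benzyl bromide, BrCc1ccccc1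
Why: Williamson ether synthesis on the phenoxide should be clean because the aldehyde and the aryl bromide are inert to carbonate; no stereocentre is formed.

Step 2
Reactants: 3 [4-(benzyloxy)-3-methoxyphenyl]methanol
Product: 4 1-(benzyloxy)-4-(chloromethyl)-2-methoxybenzene
Conditions: SOCl2, CH2Cl2, 0 °C to rt
Reagents that add atoms: thionyl chloride, O=S(Cl)Cl
Why: Deoxychlorination of an electron-rich benzylic alcohol through its chlorosulfite is fast at low temperature and should leave the aryl benzyl ether intact; no stereocentre.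

Step 3
Reactants: 4 1-(benzyloxy)-4-(chloromethyl)-2-methoxybenzene; 5 diketene (4-methylideneoxetan-2-one)
Product: 7 3-{[4-(benzyloxy)-3-methoxyphenyl]methyl}but-3-enoic acid, via benzylic Grignard reagent 6 (not isolated)
Conditions: Mg, THF, 0 °C (slow addition of 4); then 5, NiCl2 (5 mol%), THF, −78 to 0 °C; aq. HCl work-up
Reagents that add atoms: none
Why: Nickel-catalysed cross-coupling of a Grignard reagent with diketene cleaves the vinylic C–O bond of the β-lactone (insertion of low-valent nickel, transmetalation, reductive elimination) and should give the 3-substituted but-3-enoic acid directly, with the alkene already out of conjugation; no stereocentre.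

Step 4
Reactants: 7 3-{[4-(benzyloxy)-3-methoxyphenyl]methyl}but-3-enoic acid; 8 (4S)-4-benzyl-1,3-oxazolidin-2-one
Product: 10 (4S)-4-benzyl-3-(3-{[4-(benzyloxy)-3-methoxyphenyl]methyl}but-3-enoyl)-1,3-oxazolidin-2-one, via mixed pivalic anhydride 9 (not isolated)
Conditions: PivCl, Et3N, THF, −20 °C; then 8, LiCl, rt
Reagents that add atoms: none
Why: N-Acylation of the oxazolidinone by the mixed anhydride under LiCl/Et3N activation needs no strong base, so the 1,1-disubstituted alkene should stay out of conjugation; the auxiliary stereocentre is untouched.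

Step 5
Reactants: 10 (4S)-4-benzyl-3-(3-{[4-(benzyloxy)-3-methoxyphenyl]methyl}but-3-enoyl)-1,3-oxazolidin-2-one; 2 4-(benzyloxy)-3-bromo-5-methoxybenzaldehyde
Product: 12 (4S)-4-benzyl-3-[(2S,3S)-3-[4-(benzyloxy)-3-bromo-5-methoxyphenyl]-3-hydroxy-2-{3-[4-(benzyloxy)-3-methoxyphenyl]prop-1-en-2-yl}propanoyl]-1,3-oxazolidin-2-one (syn aldol), via dibutylboron Z-dienolate 11 (not isolated)
Conditions: Bu2BOTf, iPr2NEt, CH2Cl2, −78 °C; then 2, −78 to 0 °C; pH 7 buffer, MeOH, H2O2
Reagents that add atoms: none
Why: Evans syn-aldol reaction of a β,γ-unsaturated imide: the Z-boron dienolate reacts at its α-carbon through a closed Zimmerman–Traxler chair in which the benzyl group of the (4S)-auxiliary shields one enolate face, so the α-carbon (later C3) and the carbinol carbon (later C2) should be set together as the (2S,3S) syn pair.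

Step 6
Reactants: 12 syn aldol adduct (ring B bromide)
Product: 13 (1S,2R)-1-[4-(benzyloxy)-3-bromo-5-methoxyphenyl]-2-{3-[4-(benzyloxy)-3-methoxyphenyl]prop-1-en-2-yl}propane-1,3-diol
Conditions: LiBH4, MeOH (1 equiv), THF, 0 °C
Reagents that add atoms: none
Why: Reductive cleavage of the N-acyl oxazolidinone with LiBH4 should release the primary alcohol and the auxiliary without epimerising the α-carbon or touching the aryl bromide; no new stereocentre.

Step 7
Reactants: 14 5-chlorovanillin (3-chloro-4-hydroxy-5-methoxybenzaldehyde)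
Product: 15 4-(benzyloxy)-3-chloro-5-methoxybenzaldehyde
Conditions: BnBr, K2CO3, DMF, 60 °C
Reagents that add atoms: benzyl bromide, BrCc1ccccc1
Why: Williamson ether synthesis on the phenoxide as in step 1; no stereocentre.

Step 8
Reactants: 15 4-(benzyloxy)-3-chloro-5-methoxybenzaldehyde
Product: 16 [4-(benzyloxy)-3-chloro-5-methoxyphenyl]methanol
Conditions: NaBH4, MeOH/THF, 0 °C
Reagents that add atoms: none
Why: Borohydride reduction of an aryl aldehyde is chemoselective in the presence of the aryl chloride and the benzyl ether; no stereocentre.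

Step 9
Reactants: 16 [4-(benzyloxy)-3-chloro-5-methoxyphenyl]methanol
Product: 17 2-(benzyloxy)-1-chloro-5-(chloromethyl)-3-methoxybenzene
Conditions: SOCl2, CH2Cl2, 0 °C to rt
Reagents that add atoms: thionyl chloride, O=S(Cl)Cl
Why: Deoxychlorination of the benzylic alcohol through its chlorosulfite as in step 2; no stereocentre.

Step 10
Reactants: 17 2-(benzyloxy)-1-chloro-5-(chloromethyl)-3-methoxybenzene; 5 diketene
Product: 19 3-{[4-(benzyloxy)-3-chloro-5-methoxyphenyl]methyl}but-3-enoic acid, via benzylic Grignard reagent 18 (not isolated)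
Conditions: Mg, THF, 0 °C (slow addition of 17); then 5, NiCl2 (5 mol%), THF, −78 to 0 °C; aq. HCl work-up
Reagents that add atoms: none
Why: Nickel-catalysed Grignard cross-coupling with ring opening of diketene at the vinylic C–O bond as in step 3, magnesium inserting into the benzylic chloride while the aryl chloride should stay inert at 0 °C; no stereocentre.

Step 11
Reactants: 19 3-{[4-(benzyloxy)-3-chloro-5-methoxyphenyl]methyl}but-3-enoic acid; 8 (4S)-4-benzyl-1,3-oxazolidin-2-one
Product: 21 (4S)-4-benzyl-3-(3-{[4-(benzyloxy)-3-chloro-5-methoxyphenyl]methyl}but-3-enoyl)-1,3-oxazolidin-2-one, via mixed pivalic anhydride 20 (not isolated)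
Conditions: PivCl, Et3N, THF, −20 °C; then 8, LiCl, rt
Reagents that add atoms: none
Why: N-Acylation of the oxazolidinone through the mixed anhydride as in step 4, without strong base; the auxiliary stereocentre is untouched.

Step 12
Reactants: 21 (4S)-4-benzyl-3-(3-{[4-(benzyloxy)-3-chloro-5-methoxyphenyl]methyl}but-3-enoyl)-1,3-oxazolidin-2-one; 22 4-(benzyloxy)-3-methoxybenzaldehyde
Product: 24 (4S)-4-benzyl-3-[(2S,3S)-3-[4-(benzyloxy)-3-methoxyphenyl]-2-{3-[4-(benzyloxy)-3-chloro-5-methoxyphenyl]prop-1-en-2-yl}-3-hydroxypropanoyl]-1,3-oxazolidin-2-one (syn aldol), via dibutylboron Z-dienolate 23 (not isolated)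
Conditions: Bu2BOTf, iPr2NEt, CH2Cl2, −78 °C; then 22, −78 to 0 °C; pH 7 buffer, MeOH, H2O2
Reagents that add atoms: none
Why: Evans syn-aldol reaction as in step 5, the Z-boron dienolate and the (4S)-auxiliary fixing C3' and C2' together as the (2S,3S) syn pair through the chair transition state.

Step 13
Reactants: 24 syn aldol adduct (ring C chloride)
Product: 25 (1S,2R)-1-[4-(benzyloxy)-3-methoxyphenyl]-2-{3-[4-(benzyloxy)-3-chloro-5-methoxyphenyl]prop-1-en-2-yl}propane-1,3-diol
Conditions: LiBH4, MeOH (1 equiv), THF, 0 °C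
Reagents that add atoms: none
Why: Reductive cleavage of the N-acyl oxazolidinone with LiBH4 as in step 6; no new stereocentre and the aryl chloride is inert.

Step 14
Reactants: 13 diol with ring B bromide; 25 diol with ring C chloride
Product: 27 biaryl tetraol in which C5 of ring B of 13 (in place of Br) is bonded to C5 of ring C of 25 (in place of Cl); both diol units (1S,2R), via arylboronic pinacol ester 26 (not isolated)
Conditions: B2pin2, KOAc, Pd(OAc)2, SPhos, 1,4-dioxane, 90 °C; then 25, aq. K3PO4, 100 °C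
Reagents that add atoms: none
Why: Miyaura borylation of the aryl bromide followed in the same flask by Suzuki–Miyaura coupling with the aryl chloride, for which the electron-rich biarylphosphine is suited, should join ring B to ring C in the presence of free hydroxyls and isolated alkenes; the biaryl axis has one ortho substituent on each ring and is not a stereogenic element.

Step 15
Reactants: 27 biaryl tetraol
Product: 28 bis(pivalate) of 27 at the two primary hydroxyls
Conditions: PivCl (2.2 equiv), pyridine, CH2Cl2, −20 to 0 °C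
Reagents that add atoms: pivaloyl chloride, CC(C)(C)C(=O)Cl
Why: Selective esterification, the bulky acyl chloride reacting with the two primary hydroxyls well before the hindered secondary benzylic ones; stereocentres untouched.

Step 16
Reactants: 28 bis(pivalate) diol
Product: 29 bis(vinyl ether) tetraene: 28 with both benzylic hydroxyls as O–CH=CH2 ethers
Conditions: Pd(OCOCF3)2 (10 mol%), 4,7-diphenyl-1,10-phenanthroline, Et3N, butyl vinyl ether (solvent), 75 °C
Reagents that add atoms: butyl vinyl ether, C=COCCCC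
Why: Palladium-catalysed transfer vinylation exchanges the butoxy group of the vinyl ether for each secondary alcohol by alkoxypalladation and β-alkoxide elimination without breaking a carbinol C–O bond, so C2 and C2' keep their configuration.

Step 17
Reactants: 29 bis(vinyl ether) tetraene
Product: 30 bis(4-benzyl-2,3-dihydrofuran) with both rings (2S,3R); C3 bears CH2OPiv and C4=C5 is the enol ether in each ring
Conditions: Mo(=NC6H3-2,6-iPr2)(=CHCMe2Ph)[OCMe(CF3)2]2 (2 × 15 mol%), C6H6, 60 °C, 0.005 M, inert atmosphere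
Reagents that add atoms: none
Why: Ring-closing olefin metathesis of a homoallyl vinyl ether, the known route to 2,3-dihydrofurans and glycals from O-vinyl ethers: the molybdenum alkylidene exchanges with the unhindered O-vinyl group, the resulting oxygen-substituted alkylidene adds [2+2] to the neighbouring 1,1-disubstituted alkene, and cycloreversion releases the ring and a methylidene that leaves as ethene. Each ring closes as a five-membered cyclic enol ether by joining the O-vinyl carbon (C5) to C4, the new double bond being endocyclic; the two closures are independent because the diene units sit at opposite ends of the biaryl. No stereocentre is created, and C2, C3, C2' and C3' lie outside the reacting atoms, so no stereocontrol is required. The selectivity needed is chemoselectivity for ring closure over intermolecular metathesis and correct pairing of the four alkenes: each vinyl ether is five atoms from its own methylidene, any other pairing would give a large ring, and high dilution suppresses oligomers. The molybdenum imido alkylidene is chosen because it turns over with enol ethers and with 1,1-disubstituted alkenes to give trisubstituted enol ethers, and pivalate, benzyl ether and aryl methyl ether groups do not interfere.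

Step 18
Reactants: 30 bis(4-benzyl-2,3-dihydrofuran)
Product: 32 tetra-O-benzyl ether of the target with both oxolane rings (2S,3R,4S) and all four aliphatic hydroxyls free, via bis-epoxide 31 (not isolated)
Conditions: DMDO, acetone/CH2Cl2, −78 to 0 °C; evaporate; iBu2AlH (excess), CH2Cl2, −78 to 0 °C; aq. potassium sodium tartrate
Reagents that add atoms: dimethyldioxirane, CC1(C)OO1
Why: Glycal-type epoxidation followed by reductive opening of the epoxy acetal: oxygen should add to each C4=C5 bond on the face away from the adjacent C3 CH2OPiv group, which fixes C4 and C4' as S, and the Lewis-acidic hydride then opens each epoxide at the acetal carbon C5 and cleaves both pivalates in the same operation.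

Step 19
Reactants: 32 tetra-O-benzyl ether of the target
Product: 33 target CNP0269573.1
Conditions: H2 (1 atm), 10% Pd/C, EtOAc/MeOH, rt
Reagents that add atoms: none
Why: Hydrogenolysis of the four aryl benzyl ethers under neutral conditions should free the phenols while the benzylic C2–O bonds of the oxolanes, which cleave far more slowly, survive; no stereocentre is affected.

**Compound list**

1 | 5-bromovanillin (3-bromo-4-hydroxy-5-methoxybenzaldehyde) | COc1cc(C=O)cc(Br)c1O | starting material
2 | 4-(benzyloxy)-3-bromo-5-methoxybenzaldehyde | COc1cc(C=O)cc(Br)c1OCc1ccccc1 | intermediate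
3 | [4-(benzyloxy)-3-methoxyphenyl]methanol | COc1cc(CO)ccc1OCc1ccccc1 | starting material
4 | 1-(benzyloxy)-4-(chloromethyl)-2-methoxybenzene | COc1cc(CCl)ccc1OCc1ccccc1 | intermediate
5 | diketene (4-methylideneoxetan-2-one) | C=C1CC(=O)O1 | starting material
6 | [4-(benzyloxy)-3-methoxybenzyl]magnesium chloride | COc1cc(C[Mg]Cl)ccc1OCc1ccccc1 | intermediate
7 | 3-{[4-(benzyloxy)-3-methoxyphenyl]methyl}but-3-enoic acid | COc1cc(CC(=C)CC(=O)O)ccc1OCc1ccccc1 | intermediate
8 | (4S)-4-benzyl-1,3-oxazolidin-2-one | O=C1N[C@@H](Cc2ccccc2)CO1 | starting material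
9 | mixed anhydride of 7 with pivalic acid | COc1cc(CC(=C)CC(=O)OC(=O)C(C)(C)C)ccc1OCc1ccccc1 | intermediate
10 | (4S)-4-benzyl-3-(3-{[4-(benzyloxy)-3-methoxyphenyl]methyl}but-3-enoyl)-1,3-oxazolidin-2-one | COc1cc(CC(=C)CC(=O)N2C(=O)OC[C@@H]2Cc2ccccc2)ccc1OCc1ccccc1 | intermediate
11 | dibutylboron (Z)-dienolate of 10 | CCCCB(CCCC)O/C(=C\C(=C)Cc1ccc(OCc2ccccc2)c(OC)c1)N1C(=O)OC[C@@H]1Cc1ccccc1 | intermediate
12 | (4S)-4-benzyl-3-[(2S,3S)-3-[4-(benzyloxy)-3-bromo-5-methoxyphenyl]-3-hydroxy-2-{3-[4-(benzyloxy)-3-methoxyphenyl]prop-1-en-2-yl}propanoyl]-1,3-oxazolidin-2-one | O=C1OC[C@H](Cc2ccccc2)N1C(=O)[C@@H](C(=C)Cc1ccc(OCc2ccccc2)c(OC)c1)[C@H](O)c1cc(OC)c(OCc2ccccc2)c(Br)c1 | intermediate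
13 | (1S,2R)-1-[4-(benzyloxy)-3-bromo-5-methoxyphenyl]-2-{3-[4-(benzyloxy)-3-methoxyphenyl]prop-1-en-2-yl}propane-1,3-diol | OC[C@@H](C(=C)Cc1ccc(OCc2ccccc2)c(OC)c1)[C@H](O)c1cc(OC)c(OCc2ccccc2)c(Br)c1 | intermediate
14 | 5-chlorovanillin (3-chloro-4-hydroxy-5-methoxybenzaldehyde) | COc1cc(C=O)cc(Cl)c1O | starting material
15 | 4-(benzyloxy)-3-chloro-5-methoxybenzaldehyde | COc1cc(C=O)cc(Cl)c1OCc1ccccc1 | intermediate
16 | [4-(benzyloxy)-3-chloro-5-methoxyphenyl]methanol | COc1cc(CO)cc(Cl)c1OCc1ccccc1 | intermediate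
17 | 2-(benzyloxy)-1-chloro-5-(chloromethyl)-3-methoxybenzene | COc1cc(CCl)cc(Cl)c1OCc1ccccc1 | intermediate
18 | [4-(benzyloxy)-3-chloro-5-methoxybenzyl]magnesium chloride | COc1cc(C[Mg]Cl)cc(Cl)c1OCc1ccccc1 | intermediate
19 | 3-{[4-(benzyloxy)-3-chloro-5-methoxyphenyl]methyl}but-3-enoic acid | COc1cc(CC(=C)CC(=O)O)cc(Cl)c1OCc1ccccc1 | intermediate
20 | mixed anhydride of 19 with pivalic acid | COc1cc(CC(=C)CC(=O)OC(=O)C(C)(C)C)cc(Cl)c1OCc1ccccc1 | intermediate
21 | (4S)-4-benzyl-3-(3-{[4-(benzyloxy)-3-chloro-5-methoxyphenyl]methyl}but-3-enoyl)-1,3-oxazolidin-2-one | COc1cc(CC(=C)CC(=O)N2C(=O)OC[C@@H]2Cc2ccccc2)cc(Cl)c1OCc1ccccc1 | intermediate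
22 | 4-(benzyloxy)-3-methoxybenzaldehyde | COc1cc(C=O)ccc1OCc1ccccc1 | starting material
23 | dibutylboron (Z)-dienolate of 21 | CCCCB(CCCC)O/C(=C\C(=C)Cc1cc(OC)c(OCc2ccccc2)c(Cl)c1)N1C(=O)OC[C@@H]1Cc1ccccc1 | intermediate
24 | (4S)-4-benzyl-3-[(2S,3S)-3-[4-(benzyloxy)-3-methoxyphenyl]-2-{3-[4-(benzyloxy)-3-chloro-5-methoxyphenyl]prop-1-en-2-yl}-3-hydroxypropanoyl]-1,3-oxazolidin-2-one | O=C1OC[C@H](Cc2ccccc2)N1C(=O)[C@@H](C(=C)Cc1cc(OC)c(OCc2ccccc2)c(Cl)c1)[C@H](O)c1ccc(OCc2ccccc2)c(OC)c1 | intermediate
25 | (1S,2R)-1-[4-(benzyloxy)-3-methoxyphenyl]-2-{3-[4-(benzyloxy)-3-chloro-5-methoxyphenyl]prop-1-en-2-yl}propane-1,3-diol | OC[C@@H](C(=C)Cc1cc(OC)c(OCc2ccccc2)c(Cl)c1)[C@H](O)c1ccc(OCc2ccccc2)c(OC)c1 | intermediate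
26 | pinacol boronate of 13 (Bpin in place of Br on ring B) | OC[C@@H](C(=C)Cc1ccc(OCc2ccccc2)c(OC)c1)[C@H](O)c1cc(OC)c(OCc2ccccc2)c(B2OC(C)(C)C(C)(C)O2)c1 | intermediate
27 | biaryl tetraol: C5 of ring B of 13 bonded to C5 of ring C of 25, both propane-1,3-diol units (1S,2R) | OC[C@@H](C(=C)Cc1ccc(OCc2ccccc2)c(OC)c1)[C@H](O)c1cc(OC)c(OCc2ccccc2)c(-c2cc(CC(=C)[C@H](CO)[C@H](O)c3ccc(OCc4ccccc4)c(OC)c3)cc(OC)c2OCc2ccccc2)c1 | intermediate
28 | bis(pivalate) of 27 at both primary hydroxyls, units (1S,2R) | CC(C)(C)C(=O)OC[C@@H](C(=C)Cc1ccc(OCc2ccccc2)c(OC)c1)[C@H](O)c1cc(OC)c(OCc2ccccc2)c(-c2cc(CC(=C)[C@H](COC(=O)C(C)(C)C)[C@H](O)c3ccc(OCc4ccccc4)c(OC)c3)cc(OC)c2OCc2ccccc2)c1 | intermediate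
29 | bis(vinyl ether) tetraene: 28 with both benzylic hydroxyls as O-vinyl ethers, units (1S,2R) | CC(C)(C)C(=O)OC[C@@H](C(=C)Cc1ccc(OCc2ccccc2)c(OC)c1)[C@H](OC=C)c1cc(OC)c(OCc2ccccc2)c(-c2cc(CC(=C)[C@H](COC(=O)C(C)(C)C)[C@H](OC=C)c3ccc(OCc4ccccc4)c(OC)c3)cc(OC)c2OCc2ccccc2)c1 | intermediate
30 | bis(4-benzyl-2,3-dihydrofuran): both rings (2S,3R), 2-aryl, 3-(pivaloyloxymethyl), C4=C5 enol ether | COc1cc(CC2=CO[C@H](c3cc(OC)c(OCc4ccccc4)c(-c4cc(CC5=CO[C@H](c6ccc(OCc7ccccc7)c(OC)c6)[C@H]5COC(=O)C(C)(C)C)cc(OC)c4OCc4ccccc4)c3)[C@H]2COC(=O)C(C)(C)C)ccc1OCc1ccccc1 | intermediate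
31 | bis-epoxide of 30: each C4–C5 epoxide oxygen anti to the C3 CH2OPiv group and cis to the C2 aryl group | COc1cc(C[C@]23O[C@@H]3O[C@H](c3cc(OC)c(OCc4ccccc4)c(-c4cc(C[C@]56O[C@@H]6O[C@H](c6ccc(OCc7ccccc7)c(OC)c6)[C@H]5COC(=O)C(C)(C)C)cc(OC)c4OCc4ccccc4)c3)[C@H]2COC(=O)C(C)(C)C)ccc1OCc1ccccc1 | intermediate
32 | tetra-O-benzyl ether of the target (four phenols as benzyl ethers), both oxolane rings (2S,3R,4S) | COc1cc(C[C@@]2(O)CO[C@H](c3cc(OC)c(OCc4ccccc4)c(-c4cc(C[C@@]5(O)CO[C@H](c6ccc(OCc7ccccc7)c(OC)c6)[C@H]5CO)cc(OC)c4OCc4ccccc4)c3)[C@H]2CO)ccc1OCc1ccccc1 | intermediate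
33 | CNP0269573.1: ring B–ring C biaryl, both oxolane rings (2S,3R,4S) with 2-aryl, 3-hydroxymethyl, 4-hydroxy-4-benzyl | COc1cc(C[C@@]2(O)CO[C@H](c3cc(OC)c(O)c(-c4cc(C[C@@]5(O)CO[C@H](c6ccc(O)c(OC)c6)[C@H]5CO)cc(OC)c4O)c3)[C@H]2CO)ccc1O | target

**Totals.** 19 steps in all. The longest linear sequence is 13 steps (steps 7 to 19, from 14).

**Steps most likely to fail**

Step 17 (double ring-closing metathesis). The catalyst may rest as the oxygen-substituted alkylidene and turn over too slowly on the hindered 1,1-disubstituted alkenes, so that the second closure stalls while intermolecular metathesis or alkene migration into conjugation with the arenes takes over. The fallback builds the enol ethers without metathesis; it sets out from 28 and returns at 30. Both methylidene groups of 28 would be hydroborated with 9-borabicyclo[3.3.1]nonane (THF, rt; then NaBO3) to the bis(primary alcohol) F1, formed as C4 epimers of no consequence. TEMPO/PhI(OAc)2 (CH2Cl2, rt) would oxidise each primary alcohol and close it onto the benzylic hydroxyl to give the bis(γ-lactone) F2. Disiamylborane (THF, 0 °C) would reduce the lactones, but not the pivalates, to the bis(lactol) F3. MsCl/Et3N (CH2Cl2, 0 °C to reflux) would then dehydrate each lactol through its anomeric mesylate to the C4=C5 enol ether 30.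

Step 18 (epoxidation and reductive opening). Oxygen transfer may show poor facial selectivity, because the C2 aryl group stands on the very face that must be attacked, and the strained epoxy acetal may be lost by solvolysis or 1,2-shift before hydride arrives. The fallback replaces epoxidation–reduction by hydroboration–oxidation; it sets out from 30 and returns at 32. BH3·SMe2 (THF, 0 °C) should place boron on C4, β to the ring oxygen, and hydrogen on C5 in a syn addition anti to the C3 side chain. Oxidation with NaBO3, with retention at carbon, would give the bis(tertiary alcohol) bis(pivalate) F4 without any epoxide. iBu2AlH (CH2Cl2, −78 °C) would then remove the pivalates to give 32.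

Step 10 (Grignard opening of diketene). Homocoupling may occur during formation of the electron-rich benzylic Grignard reagent, the reagent may add uncatalysed to the lactone carbonyl of diketene, and low-valent nickel may insert into the aryl chloride. Step 3 is the same reaction on the simpler chloride 4 and is exposed to the first two processes only. The fallback uses a zinc reagent and a separate oxidation; it sets out from 17 and returns at 19. Zinc insertion (Zn dust, LiCl, THF, rt) would give the benzylic zinc chloride F5, which forms without homocoupling and tolerates the aryl chloride. Negishi coupling with commercial 3-bromobut-3-en-1-ol (Pd(PPh3)4, THF, 50 °C; the free hydroxyl is tolerated) would give the homoallylic alcohol F6. TEMPO/PhI(OAc)2 in MeCN/aqueous pH 7 buffer would oxidise F6 to acid 19.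

**Further compounds**

F1 | step 17 | bis(primary alcohol) from hydroboration of both methylidene groups of 28 (C4 and C4' epimers) | CC(C)(C)C(=O)OC[C@@H](C(CO)Cc1ccc(OCc2ccccc2)c(OC)c1)[C@H](O)c1cc(OC)c(OCc2ccccc2)c(-c2cc(CC(CO)[C@H](COC(=O)C(C)(C)C)[C@H](O)c3ccc(OCc4ccccc4)c(OC)c3)cc(OC)c2OCc2ccccc2)c1
F2 | step 17 | bis(γ-lactone): each ring O1–C2(aryl)–C3(CH2OPiv)–C4(benzyl)–C5(=O), C2/C3 as in 30, C4 epimers | O=C1O[C@H](c2cc(OC)c(OCc3ccccc3)c(-c3cc(CC4C(=O)O[C@H](c5ccc(OCc6ccccc6)c(OC)c5)[C@H]4COC(=O)C(C)(C)C)cc(OC)c3OCc3ccccc3)c2)[C@@H](COC(=O)C(C)(C)C)C1Cc1ccc(OCc2ccccc2)c(OC)c1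
F3 | step 17 | bis(lactol): F2 with each C5 carbonyl reduced to the hemiacetal (anomers) | OC1O[C@H](c2cc(OC)c(OCc3ccccc3)c(-c3cc(CC4C(O)O[C@H](c5ccc(OCc6ccccc6)c(OC)c5)[C@H]4COC(=O)C(C)(C)C)cc(OC)c3OCc3ccccc3)c2)[C@@H](COC(=O)C(C)(C)C)C1Cc1ccc(OCc2ccccc2)c(OC)c1
F4 | step 18 | bis(pivalate) of 32 at both primary hydroxyls, rings (2S,3R,4S) | COc1cc(C[C@@]2(O)CO[C@H](c3cc(OC)c(OCc4ccccc4)c(-c4cc(C[C@@]5(O)CO[C@H](c6ccc(OCc7ccccc7)c(OC)c6)[C@H]5COC(=O)C(C)(C)C)cc(OC)c4OCc4ccccc4)c3)[C@H]2COC(=O)C(C)(C)C)ccc1OCc1ccccc1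
F5 | step 10 | [4-(benzyloxy)-3-chloro-5-methoxybenzyl]zinc chloride | COc1cc(C[Zn]Cl)cc(Cl)c1OCc1ccccc1
F6 | step 10 | 3-{[4-(benzyloxy)-3-chloro-5-methoxyphenyl]methyl}but-3-en-1-ol | COc1cc(CC(=C)CCO)cc(Cl)c1OCc1ccccc1
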